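**Plan**
The target has a trans-decalin (ring A C1–C5/C10, ring B C5–C10), a chain C11–C15 and a butenolide (ring C: O16, C16–C19). C15 and C16 carry a threo diol flanked by C14 and C17, which is the four-carbon skeleton and configuration of diethyl L-tartrate (1), so ring C can be built last on an intact tartrate diol.
Cuts, in retrosynthetic order: ring C at O16–C19 and C17=C18; then the chain at C12–C13 (sp3–sp2) into a ring A/B iodide C1–C12 drawn from (+)-larixol (2) and an (E)-vinyl iodide C13–C17 drawn from 1; C18–C19 come from Ph3P=C=C=O (3).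
Forward: 1 is desymmetrised and carried to the C13–C17 vinyl iodide ketone (steps 1–11); 2, with rings A and B preformed, is trimmed to C12 and oxidised at C8 and C23 (steps 12–20); Negishi coupling joins C12–C13 (step 21); PMB removal, closure of ring C and desilylation finish (steps 22–24).
Stereochemistry: C15 and C16 are carried unchanged from 1; C5, C6, C9 and C10 come from 2; C8 is set by α-face epoxidation and hydride opening; C4 by 1,5-hydrogen transfer to the 6α-oxygen, which can reach only the α-methyl; E-C13=C14 by syn-hydrozirconation and coupling with retention.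

Key step: step 23

Remark: C20 is the methyl on C10, C21 that on C13, C22 the carbon on C8, C23 the α-carbon and C24 the β-methyl on C4, C25 the methyl on C17; (+)-larixol is assumed to be purchasable as the isolated larch diterpenoid.

**Fragment 1 (C13–C17) from diethyl L-tartrate**

Step 1
Reactants: 1 diethyl L-tartrate
Product: 4 diethyl (2R,3R)-2-(tert-butyldimethylsilyloxy)-3-hydroxybutanedioate
Conditions: TBSCl (1.05 equiv), imidazole, DMF, 0 °C
Reagents that add atoms: tert-butyldimethylsilyl chloride, CC(C)(C)[Si](C)(C)Cl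
Why: Mono-silylation of a C2-symmetric diol, in which both hydroxyls are equivalent and the second is slowed by the neighbouring silyl ether, tells the future O15 (silylated) from O16 (free) without touching either stereocentre.

Step 2
Reactants: 4 mono-TBS tartrate
Product: 5 ethyl (2R,3S)-2-(tert-butyldimethylsilyloxy)-3,4-dihydroxybutanoate
Conditions: BH3·SMe2, NaBH4 (5 mol %), THF, rt; MeOH quench
Reagents that add atoms: none
Why: Hydroxyl-directed borane reduction (Saito conditions), in which the alkoxyborane formed at the free C16 hydroxyl delivers hydride only to the adjacent ester, so C17 becomes CH2OH while the ester next to the silyl ether (future C14) is kept.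

Step 3
Reactants: 5 diol ester
Product: 6 ethyl (2R)-2-(tert-butyldimethylsilyloxy)-2-[(4S)-2-(4-methoxyphenyl)-1,3-dioxolan-4-yl]acetate (both acetal epimers)
Conditions: 4-MeOC6H4CH(OMe)2, PPTS (cat.), CH2Cl2, rt
Reagents that add atoms: 4-methoxybenzaldehyde dimethyl acetal, COC(OC)c1ccc(OC)cc1
Why: Acid-catalysed transacetalisation of the terminal 1,2-diol to a five-membered 4-methoxybenzylidene acetal; the new acetal carbon forms as a mixture of epimers, which is harmless because step 8 reduces it to a CH2.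

Step 4
Reactants: 6 acetal ester
Product: 7 (2R)-2-(tert-butyldimethylsilyloxy)-2-[(4S)-2-(4-methoxyphenyl)-1,3-dioxolan-4-yl]acetaldehyde
Conditions: DIBAL-H (1.1 equiv), CH2Cl2, −78 °C
Reagents that add atoms: none
Why: Partial reduction of an α-silyloxy ester with DIBAL-H, whose tetrahedral aluminium hemiacetal persists at low temperature and releases the C14 aldehyde only on work-up, without epimerising C15.

Step 5
Reactants: 7 aldehyde
Product: 8 (4S)-4-[(1S)-3,3-dibromo-1-(tert-butyldimethylsilyloxy)prop-2-en-1-yl]-2-(4-methoxyphenyl)-1,3-dioxolane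
Conditions: CBr4, PPh3, 2,6-lutidine, CH2Cl2, 0 °C
Reagents that add atoms: carbon tetrabromide, BrC(Br)(Br)Br
Why: First stage of the Corey–Fuchs sequence, a Wittig reaction with Ph3P=CBr2 made in the flask, which adds C13 under non-basic conditions while lutidine shields the acetal from acid.

Step 6
Reactants: 8 dibromoalkene
Product: 10 (4S)-4-[(1S)-1-(tert-butyldimethylsilyloxy)but-2-yn-1-yl]-2-(4-methoxyphenyl)-1,3-dioxolane, via lithium acetylide 9 (not isolated)
Conditions: n-BuLi (2.1 equiv), THF, −78 °C; then MeI, −78 °C to rt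
Reagents that add atoms: iodomethane, CI
Why: Second stage of the Corey–Fuchs sequence, in which bromine–lithium exchange and carbenoid rearrangement give the lithium acetylide that is methylated in the same flask to install C21.

Step 7
Reactants: 10 methylalkyne
Product: 12 (4S)-4-[(1S,2E)-1-(tert-butyldimethylsilyloxy)-3-iodobut-2-en-1-yl]-2-(4-methoxyphenyl)-1,3-dioxolane, via alkenylzirconocene chloride 11 (not isolated)
Conditions: Cp2Zr(H)Cl (2.5 equiv), THF, 50 °C; then I2, 0 °C
Reagents that add atoms: iodine, II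
Why: Hydrozirconation–iodination, in which Cp2Zr(H)Cl adds syn and excess reagent equilibrates zirconium onto the less hindered methyl-bearing C13, so iodinolysis with retention should give the E vinyl iodide with C21 cis to C15.

Step 8
Reactants: 12 vinyl iodide acetal
Product: 13 (2S,3S,4E)-3-(tert-butyldimethylsilyloxy)-5-iodo-2-(4-methoxybenzyloxy)hex-4-en-1-ol
Conditions: DIBAL-H (3 equiv), CH2Cl2, −78 to 0 °C
Reagents that add atoms: none
Why: Regioselective reductive opening of a 4-methoxybenzylidene acetal with DIBAL-H, which coordinates the less hindered primary oxygen and so leaves the PMB group on the secondary O16 and frees the C17 alcohol.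

Step 9
Reactants: 13 primary alcohol
Product: 14 (2R,3S,4E)-3-(tert-butyldimethylsilyloxy)-5-iodo-2-(4-methoxybenzyloxy)hex-4-enal
Conditions: Dess–Martin periodinane, CH2Cl2, rt
Reagents that add atoms: none
Why: Dess–Martin oxidation of a primary alcohol under near-neutral conditions that should not epimerise the α-alkoxy aldehyde or affect the vinyl iodide.

Step 10
Reactants: 14 aldehyde
Product: 15 (3S,4S,5E)-4-(tert-butyldimethylsilyloxy)-6-iodo-3-(4-methoxybenzyloxy)hept-5-en-2-ol (both C2 epimers)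
Conditions: MeMgBr, THF, −78 °C
Reagents that add atoms: methylmagnesium bromide, C[Mg]Br
Why: Grignard addition to the aldehyde brings in C25; the new C17 carbinol centre is uncontrolled and is erased by the oxidation in step 11.

Step 11
Reactants: 15 carbinol
Product: 16 (3R,4S,5E)-4-(tert-butyldimethylsilyloxy)-6-iodo-3-(4-methoxybenzyloxy)hept-5-en-2-one
Conditions: Dess–Martin periodinane, CH2Cl2, rt
Reagents that add atoms: none
Why: Dess–Martin oxidation converges both carbinol epimers on the C17 methyl ketone under non-basic conditions, so C16 and the β-silyloxy group are not put at risk.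

**Fragment 2 (C1–C12) from (+)-larixol**

Step 12
Reactants: 2 (+)-larixol
Product: 17 6α-hydroxy-8(22)-methylene C13 methyl ketone (9β-CH2CH2COCH3 chain on the 4,4,10β-trimethyl trans-decalin)
Conditions: KMnO4, acetone/H2O, 0 °C to rt
Reagents that add atoms: none
Why: Permanganate degradation of the vinyl carbinol (dihydroxylation, then glycol cleavage down to the ketone), an established side-chain cleavage of labdane tertiary allylic alcohols in which the hindered exocyclic alkene and the secondary alcohol react more slowly.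

Step 13
Reactants: 17 methyl ketone
Product: 19 8α,22-epoxy-6α-hydroxy 12-acetate, via epoxy ketone 18 (not isolated)
Conditions: (CF3CO)2O, urea·H2O2, Na2HPO4, CH2Cl2, 0 °C to rt
Reagents that add atoms: trifluoroperacetic acid, OOC(=O)C(F)(F)F
Why: Prilezhaev epoxidation followed by Baeyer–Villiger oxidation with buffered CF3CO3H; the peracid should approach the exocyclic alkene from the α face, away from the axial C20 methyl and guided by the 6α-hydroxyl, and the primary C12 migrates in preference to methyl to give the acetate.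

Step 14
Reactants: 19 epoxy acetate
Product: 22 6α,23:8α,22-diepoxy 12-acetate (tetrahydrofuran bridging O6 and the 4α-CH2), via hypoiodite 20 (not isolated), via 23-iodo alcohol 21 (not isolated)
Conditions: PhI(OAc)2, I2, cyclohexane/CH2Cl2, hν (tungsten lamp), 40 °C
Reagents that add atoms: none
Why: Suárez hypoiodite reaction, in which the C6 oxyl radical abstracts hydrogen through a six-membered transition state from the only δ C–H within reach, the α-methyl C23 lying peri to the equatorial 6α-oxygen, and O6 then displaces the resulting iodide, so C4 becomes a stereocentre with its oxidised carbon α.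

Step 15
Reactants: 22 cyclic ether
Product: 23 23,6α-olide 8α,22-epoxy 12-acetate (γ-lactone with C23 as carbonyl)
Conditions: RuCl3 hydrate (cat.), NaIO4, EtOAc/MeCN/H2O, rt
Reagents that add atoms: ruthenium tetroxide, O=[Ru](=O)(=O)=O (made in the flask; sodium periodate, [Na+].[O-]I(=O)(=O)=O, is the terminal oxidant)
Why: RuO4 oxidation of a cyclic ether to a lactone (the ambroxide-to-sclareolide transformation), which attacks the O–CH2 carbon C23 in preference to the O–CH carbon C6 and leaves ester and epoxide alone.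

Step 16
Reactants: 23 lactone
Product: 24 6α,8α,12,23-tetraol
Conditions: LiAlH4, THF, 0 °C to reflux
Reagents that add atoms: none
Why: Exhaustive hydride reduction opens the lactone to the 6α,23-diol, cleaves the acetate and opens the spiro-epoxide by SN2 attack at its CH2 carbon C22, which leaves the C8–O bond untouched and so gives the 8α-hydroxy-8β-methyl centre.

Step 17
Reactants: 24 tetraol
Product: 25 6α,8α,23-triol 12-pivalate
Conditions: PivCl (1.05 equiv), pyridine, CH2Cl2, −20 °C
Reagents that add atoms: pivaloyl chloride, CC(C)(C)C(Cl)=O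
Why: Selective acylation with the bulky pivaloyl chloride should pick the unhindered primary C12 hydroxyl over the neopentyl C23, secondary C6 and tertiary C8 hydroxyls.

Step 18
Reactants: 25 triol pivalate
Product: 26 6α,8α,23-tris(triethylsilyloxy) 12-pivalate
Conditions: TESOTf (4 equiv), 2,6-lutidine, CH2Cl2, −78 °C to rt
Reagents that add atoms: triethylsilyl trifluoromethanesulfonate, CC[Si](CC)(CC)OS(=O)(=O)C(F)(F)F
Why: Silyl triflate silylation is forceful enough for the tertiary C8 hydroxyl and also masks O6 and O23, which prevents the ready cyclisation of an activated C12 onto O8 in step 20.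

Step 19
Reactants: 26 silylated pivalate
Product: 27 6α,8α,23-tris(triethylsilyloxy) 12-alcohol
Conditions: DIBAL-H, CH2Cl2, −78 °C
Reagents that add atoms: none
Why: Reductive cleavage of the pivalate with DIBAL-H, to which silyl ethers are inert.

Step 20
Reactants: 27 primary alcohol
Product: 28 6α,8α,23-tris(triethylsilyloxy) 12-iodide
Conditions: I2, PPh3, imidazole, CH2Cl2, 0 °C to rt
Reagents that add atoms: iodine, II
Why: Appel iodination, an SN2 displacement of the alkoxyphosphonium by iodide at the unhindered primary carbon under imidazole buffering that triethylsilyl ethers tolerate.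

**Union and completion**

Step 21
Reactants: 28 C12 iodide; 16 vinyl iodide ketone
Product: 30 (13E,15S,16R)-15-(tert-butyldimethylsilyloxy)-16-(4-methoxybenzyloxy)-6α,8α,23-tris(triethylsilyloxy) C17 methyl ketone, via alkylzinc iodide 29 (not isolated)
Conditions: 28, Zn dust, LiCl, THF, 40 °C; then 16, Pd(PPh3)4 (5 mol %), rt to 45 °C
Reagents that add atoms: none
Why: Negishi sp3–sp2 coupling, in which the primary alkylzinc iodide from LiCl-promoted zinc insertion does not add to the ketone of 16 and couples at zerovalent palladium with retention of the E geometry, the base-free medium sparing the epimerisable C16.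

Step 22
Reactants: 30 PMB ether
Product: 31 (13E,15S,16R)-15-(tert-butyldimethylsilyloxy)-16-hydroxy-6α,8α,23-tris(triethylsilyloxy) C17 methyl ketone
Conditions: DDQ, CH2Cl2/pH 7 buffer, 0 °C
Reagents that add atoms: none
Why: Oxidative cleavage of the 4-methoxybenzyl ether with DDQ via the benzylic oxocarbenium ion, under buffered neutral conditions that should leave the silyl ethers, the trisubstituted alkene and the configuration at C16 untouched.

Step 23
Reactants: 31 C16-hydroxy C17 methyl ketone; 3 triphenylphosphoranylideneketene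
Product: 33 (13E,15S,16S)-15-(tert-butyldimethylsilyloxy)-6α,8α,23-tris(triethylsilyloxy) butenolide (silylated target), via ester ylide 32 (not isolated)
Conditions: Ph3P=C=C=O (1.3 equiv), toluene, 90 °C
Reagents that add atoms: none
Why: The C16 hydroxyl adds across the C=C of the cumulated ylide to give the stabilised ester ylide 32, whose ylide carbon C18 attacks the neighbouring C17 ketone, and the oxaphosphetane collapses with loss of Ph3PO, so O16–C19 and C17=C18 form in one flask. The closest known reaction is the butenolide synthesis from α-hydroxy ketones and this ketenylidene phosphorane (acylation, then intramolecular Wittig olefination). Ring C closes in the 5-exo-trig mode, C18 attacking the C17 carbonyl carbon with its oxygen outside the forming ring, which fixes the alkene at C17=C18 and the methyl C25 on C17. No stereocentre is created; C16 only has to keep the configuration inherited from 1, and the neutral, base-free medium protects this ketone-activated C–H. The step needs acylation of a single hydroxyl, which is secured because O15 carries TBS and O6, O8 and O23 carry TES. The ester-stabilised ylide has no other carbonyl within reach, so no competing olefination is expected.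

Step 24
Reactants: 33 silylated target
Product: 34 CNP0255788.1
Conditions: HF·pyridine, pyridine, THF, 0 °C to rt
Reagents that add atoms: none
Why: Fluoride cleavage of all four silyl ethers with buffered HF·pyridine, chosen on the acidic side because the butenolide with its acidic C16–H would not tolerate basic fluoride sources.

**Compound list**
1 | diethyl L-tartrate, diethyl (2R,3R)-2,3-dihydroxybutanedioate | CCOC(=O)[C@H](O)[C@@H](O)C(=O)OCC | starting material
2 | (+)-larixol, (13S)-labda-8(17),14-diene-6α,13-diol (labdane locants in this name only) | C=C[C@@](C)(O)CC[C@@H]1[C@@]2(C)CCCC(C)(C)[C@@H]2[C@@H](O)CC1=C | starting material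
3 | triphenylphosphoranylideneketene | O=C=C=P(c1ccccc1)(c1ccccc1)c1ccccc1 | starting material
4 | diethyl (2R,3R)-2-(tert-butyldimethylsilyloxy)-3-hydroxybutanedioate | CCOC(=O)[C@H](O)[C@@H](O[Si](C)(C)C(C)(C)C)C(=O)OCC | intermediate
5 | ethyl (2R,3S)-2-(tert-butyldimethylsilyloxy)-3,4-dihydroxybutanoate | OC[C@H](O)[C@@H](O[Si](C)(C)C(C)(C)C)C(=O)OCC | intermediate
6 | ethyl (2R)-2-(tert-butyldimethylsilyloxy)-2-[(4S)-2-(4-methoxyphenyl)-1,3-dioxolan-4-yl]acetate (acetal epimers) | COc1ccc(cc1)C1OC[C@H](O1)[C@@H](O[Si](C)(C)C(C)(C)C)C(=O)OCC | intermediate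
7 | (2R)-2-(tert-butyldimethylsilyloxy)-2-[(4S)-2-(4-methoxyphenyl)-1,3-dioxolan-4-yl]acetaldehyde | COc1ccc(cc1)C1OC[C@H](O1)[C@@H](O[Si](C)(C)C(C)(C)C)C=O | intermediate
8 | (4S)-4-[(1S)-3,3-dibromo-1-(tert-butyldimethylsilyloxy)prop-2-en-1-yl]-2-(4-methoxyphenyl)-1,3-dioxolane | COc1ccc(cc1)C1OC[C@H](O1)[C@@H](O[Si](C)(C)C(C)(C)C)C=C(Br)Br | intermediate
9 | lithium acetylide of the C13–C17 fragment (C13–Li) | COc1ccc(cc1)C1OC[C@H](O1)[C@@H](O[Si](C)(C)C(C)(C)C)C#C[Li] | intermediate
10 | (4S)-4-[(1S)-1-(tert-butyldimethylsilyloxy)but-2-yn-1-yl]-2-(4-methoxyphenyl)-1,3-dioxolane | COc1ccc(cc1)C1OC[C@H](O1)[C@@H](O[Si](C)(C)C(C)(C)C)C#CC | intermediate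
11 | (E)-alkenylzirconocene chloride, zirconium on C13 | COc1ccc(cc1)C1OC[C@H](O1)[C@@H](O[Si](C)(C)C(C)(C)C)/C=C(\C)[Zr](Cl)(C1C=CC=C1)C1C=CC=C1 | intermediate
12 | (4S)-4-[(1S,2E)-1-(tert-butyldimethylsilyloxy)-3-iodobut-2-en-1-yl]-2-(4-methoxyphenyl)-1,3-dioxolane | COc1ccc(cc1)C1OC[C@H](O1)[C@@H](O[Si](C)(C)C(C)(C)C)/C=C(\C)I | intermediate
13 | (2S,3S,4E)-3-(tert-butyldimethylsilyloxy)-5-iodo-2-(4-methoxybenzyloxy)hex-4-en-1-ol | OC[C@H](OCc1ccc(OC)cc1)[C@@H](O[Si](C)(C)C(C)(C)C)/C=C(\C)I | intermediate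
14 | (2R,3S,4E)-3-(tert-butyldimethylsilyloxy)-5-iodo-2-(4-methoxybenzyloxy)hex-4-enal | O=C[C@H](OCc1ccc(OC)cc1)[C@@H](O[Si](C)(C)C(C)(C)C)/C=C(\C)I | intermediate
15 | (3S,4S,5E)-4-(tert-butyldimethylsilyloxy)-6-iodo-3-(4-methoxybenzyloxy)hept-5-en-2-ol (C2 epimers) | CC(O)[C@H](OCc1ccc(OC)cc1)[C@@H](O[Si](C)(C)C(C)(C)C)/C=C(\C)I | intermediate
16 | (3R,4S,5E)-4-(tert-butyldimethylsilyloxy)-6-iodo-3-(4-methoxybenzyloxy)hept-5-en-2-one | CC(=O)[C@H](OCc1ccc(OC)cc1)[C@@H](O[Si](C)(C)C(C)(C)C)/C=C(\C)I | intermediate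
17 | 6α-hydroxy-8(22)-methylene C13 methyl ketone (4,4,10β-trimethyl trans-decalin, 9β-CH2CH2COCH3) | CC(=O)CC[C@@H]1[C@@]2(C)CCCC(C)(C)[C@@H]2[C@@H](O)CC1=C | intermediate
18 | 8α,22-epoxy-6α-hydroxy C13 methyl ketone | CC(=O)CC[C@@H]1[C@@]2(C)CCCC(C)(C)[C@@H]2[C@@H](O)C[C@@]1(C3)O3 | intermediate
19 | 8α,22-epoxy-6α-hydroxy 12-acetate | CC(=O)OCC[C@@H]1[C@@]2(C)CCCC(C)(C)[C@@H]2[C@@H](O)C[C@@]1(C3)O3 | intermediate
20 | C6 hypoiodite of 19 | CC(=O)OCC[C@@H]1[C@@]2(C)CCCC(C)(C)[C@@H]2[C@@H](OI)C[C@@]1(C3)O3 | intermediate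
21 | 23-iodo-6α-hydroxy 8α,22-epoxy 12-acetate (4α-CH2I, 4β-CH3) | CC(=O)OCC[C@@H]1[C@@]2(C)CCC[C@@](C)(CI)[C@@H]2[C@@H](O)C[C@@]1(C3)O3 | intermediate
22 | 6α,23:8α,22-diepoxy 12-acetate | CC(=O)OCC[C@@H]1[C@@]2(C)CCC[C@@](C)(CO4)[C@@H]2[C@@H]4C[C@@]1(C3)O3 | intermediate
23 | 23,6α-olide 8α,22-epoxy 12-acetate | CC(=O)OCC[C@@H]1[C@@]2(C)CCC[C@@](C)(C(=O)O4)[C@@H]2[C@@H]4C[C@@]1(C3)O3 | intermediate
24 | 6α,8α,12,23-tetraol (C1–C12 decalin with 8β-, 10β- and 4β-methyl) | OCC[C@@H]1[C@@]2(C)CCC[C@@](C)(CO)[C@@H]2[C@@H](O)C[C@@]1(C)O | intermediate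
25 | 6α,8α,23-triol 12-pivalate | CC(C)(C)C(=O)OCC[C@@H]1[C@@]2(C)CCC[C@@](C)(CO)[C@@H]2[C@@H](O)C[C@@]1(C)O | intermediate
26 | 6α,8α,23-tris(triethylsilyloxy) 12-pivalate | CC(C)(C)C(=O)OCC[C@@H]1[C@@]2(C)CCC[C@@](C)(CO[Si](CC)(CC)CC)[C@@H]2[C@@H](O[Si](CC)(CC)CC)C[C@@]1(C)O[Si](CC)(CC)CC | intermediate
27 | 6α,8α,23-tris(triethylsilyloxy) 12-alcohol | OCC[C@@H]1[C@@]2(C)CCC[C@@](C)(CO[Si](CC)(CC)CC)[C@@H]2[C@@H](O[Si](CC)(CC)CC)C[C@@]1(C)O[Si](CC)(CC)CC | intermediate
28 | 6α,8α,23-tris(triethylsilyloxy) 12-iodide | ICC[C@@H]1[C@@]2(C)CCC[C@@](C)(CO[Si](CC)(CC)CC)[C@@H]2[C@@H](O[Si](CC)(CC)CC)C[C@@]1(C)O[Si](CC)(CC)CC | intermediate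
29 | C12 alkylzinc iodide of 28 | I[Zn]CC[C@@H]1[C@@]2(C)CCC[C@@](C)(CO[Si](CC)(CC)CC)[C@@H]2[C@@H](O[Si](CC)(CC)CC)C[C@@]1(C)O[Si](CC)(CC)CC | intermediate
30 | (13E,15S,16R)-15-(tert-butyldimethylsilyloxy)-16-(4-methoxybenzyloxy)-6α,8α,23-tris(triethylsilyloxy) C17 methyl ketone | CC(=O)[C@H](OCc1ccc(OC)cc1)[C@@H](O[Si](C)(C)C(C)(C)C)/C=C(\C)CC[C@@H]1[C@@]2(C)CCC[C@@](C)(CO[Si](CC)(CC)CC)[C@@H]2[C@@H](O[Si](CC)(CC)CC)C[C@@]1(C)O[Si](CC)(CC)CC | intermediate
31 | (13E,15S,16R)-15-(tert-butyldimethylsilyloxy)-16-hydroxy-6α,8α,23-tris(triethylsilyloxy) C17 methyl ketone | CC(=O)[C@H](O)[C@@H](O[Si](C)(C)C(C)(C)C)/C=C(\C)CC[C@@H]1[C@@]2(C)CCC[C@@](C)(CO[Si](CC)(CC)CC)[C@@H]2[C@@H](O[Si](CC)(CC)CC)C[C@@]1(C)O[Si](CC)(CC)CC | intermediate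
32 | 16-O-(triphenylphosphoranylideneacetyl) ester ylide of 31 | CC(=O)[C@H](OC(=O)C=P(c1ccccc1)(c1ccccc1)c1ccccc1)[C@@H](O[Si](C)(C)C(C)(C)C)/C=C(\C)CC[C@@H]1[C@@]2(C)CCC[C@@](C)(CO[Si](CC)(CC)CC)[C@@H]2[C@@H](O[Si](CC)(CC)CC)C[C@@]1(C)O[Si](CC)(CC)CC | intermediate
33 | (13E,15S,16S)-15-(tert-butyldimethylsilyloxy)-6α,8α,23-tris(triethylsilyloxy) butenolide (silylated target) | CC1=CC(=O)O[C@@H]1[C@@H](O[Si](C)(C)C(C)(C)C)/C=C(\C)CC[C@@H]2[C@@]3(C)CCC[C@@](C)(CO[Si](CC)(CC)CC)[C@@H]3[C@@H](O[Si](CC)(CC)CC)C[C@@]2(C)O[Si](CC)(CC)CC | intermediate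
34 | CNP0255788.1, (13E,15S,16S)-6α,8α,15,23-tetrahydroxy butenolide (17-en-19,16-olide) | CC1=CC(=O)O[C@@H]1[C@@H](O)/C=C(\C)CC[C@@H]1[C@@]2(C)CCC[C@@](C)(CO)[C@@H]2[C@@H](O)C[C@@]1(C)O | target

**Count**
Total: 24 steps. Longest linear sequence: 15 steps (steps 1–11, then 21–24); the larixol branch is 13 steps (12–20, then 21–24).

**Steps most likely to fail**

Step 14. The C6 oxyl radical may fragment (β-scission of C5–C6) or be over-oxidised to the ketone faster than it abstracts hydrogen from C23, and the iodine electrophiles may open the acid-labile spiro-epoxide. The fallback leaves the route at 19 and replaces the radical by a silicon tether. Compound 19 is silylated with Et2SiH2 ([Ir(cod)OMe]2 cat., THF) to the diethylhydrosilyl ether F1. Rhodium-catalysed intramolecular C–H silylation ([Rh(cod)Cl]2, Xantphos, norbornene, THF, 100 °C) should close the six-membered oxasilinane F2 on the C23 methyl. Tamao–Fleming oxidation (H2O2, KHCO3, KF, THF/MeOH) then gives the 6α,23-diol 12-acetate F3. LiAlH4 under the conditions of step 16 opens the epoxide and cleaves the acetate, and the route is rejoined at tetraol 24, bypassing steps 14 and 15.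

Step 21. Zinc insertion may stall, the alkyl metal may be lost by protonolysis or β-hydride elimination at palladium, or the α-alkoxy ketone of 16 may be enolised. The fallback sets out from 28 and the ketone-free acetal 12. Iodide 28 is converted with t-BuLi (Et2O, −78 °C) and B-methoxy-9-BBN into the lithium alkylborate F4. B-alkyl Suzuki–Miyaura coupling with 12 (Pd(dppf)Cl2, AsPh3, Cs2CO3, DMF/H2O, rt) gives the coupled acetal F5. The C17 ketone is then built after the union exactly as in steps 8–11: DIBAL-H opening to the primary alcohol F6, Dess–Martin oxidation to the aldehyde F7, MeMgBr addition to the carbinol F8 and a second Dess–Martin oxidation, which returns to the route at 30.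

Step 23. Acylation may be slower than isomerisation of the ketol (enediol shift of the carbonyl to C16, or silyl migration from O15 to O16), or the sequence may stall at the ester ylide because the ketone is hindered. The fallback sets out from 31 and forms the same two bonds in two stages. Esterification with diethylphosphonoacetic acid (DCC, DMAP, CH2Cl2, 0 °C) gives the C16 phosphonoacetate F9, and intramolecular Horner–Wadsworth–Emmons olefination under Masamune–Roush conditions (LiCl, i-Pr2NEt, MeCN, rt) closes ring C and returns to the route at 33.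

**Further compounds**
F1 | step 14 | diethylhydrosilyl ether of 19 | CC(=O)OCC[C@@H]1[C@@]2(C)CCCC(C)(C)[C@@H]2[C@@H](O[SiH](CC)CC)C[C@@]1(C3)O3
F2 | step 14 | oxasilinane bridging O6 and C23 (diethylsilylene), 8α,22-epoxy 12-acetate | CC(=O)OCC[C@@H]1[C@@]2(C)CCC[C@@](C)(C[Si](CC)(CC)O4)[C@@H]2[C@@H]4C[C@@]1(C3)O3
F3 | step 14 | 6α,23-dihydroxy-8α,22-epoxy 12-acetate | CC(=O)OCC[C@@H]1[C@@]2(C)CCC[C@@](C)(CO)[C@@H]2[C@@H](O)C[C@@]1(C3)O3
F4 | step 21 | lithium B-(C12 alkyl)-B-methoxy-9-borabicyclo[3.3.1]nonane borate | [Li+].CO[B-]1(CC[C@@H]2[C@@]3(C)CCC[C@@](C)(CO[Si](CC)(CC)CC)[C@@H]3[C@@H](O[Si](CC)(CC)CC)C[C@@]2(C)O[Si](CC)(CC)CC)C2CCCC1CCC2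
F5 | step 21 | coupled 16,17-O-(4-methoxybenzylidene) acetal (13E; 15-OTBS; 6α,8α,23-tris-OTES) | COc1ccc(cc1)C1OC[C@H](O1)[C@@H](O[Si](C)(C)C(C)(C)C)/C=C(\C)CC[C@@H]1[C@@]2(C)CCC[C@@](C)(CO[Si](CC)(CC)CC)[C@@H]2[C@@H](O[Si](CC)(CC)CC)C[C@@]1(C)O[Si](CC)(CC)CC
F6 | step 21 | coupled C17 primary alcohol with 16-OPMB | OC[C@H](OCc1ccc(OC)cc1)[C@@H](O[Si](C)(C)C(C)(C)C)/C=C(\C)CC[C@@H]1[C@@]2(C)CCC[C@@](C)(CO[Si](CC)(CC)CC)[C@@H]2[C@@H](O[Si](CC)(CC)CC)C[C@@]1(C)O[Si](CC)(CC)CC
F7 | step 21 | coupled C17 aldehyde with 16-OPMB | O=C[C@H](OCc1ccc(OC)cc1)[C@@H](O[Si](C)(C)C(C)(C)C)/C=C(\C)CC[C@@H]1[C@@]2(C)CCC[C@@](C)(CO[Si](CC)(CC)CC)[C@@H]2[C@@H](O[Si](CC)(CC)CC)C[C@@]1(C)O[Si](CC)(CC)CC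
F8 | step 21 | coupled C17 methyl carbinol with 16-OPMB (C17 epimers) | CC(O)[C@H](OCc1ccc(OC)cc1)[C@@H](O[Si](C)(C)C(C)(C)C)/C=C(\C)CC[C@@H]1[C@@]2(C)CCC[C@@](C)(CO[Si](CC)(CC)CC)[C@@H]2[C@@H](O[Si](CC)(CC)CC)C[C@@]1(C)O[Si](CC)(CC)CC
F9 | step 23 | 16-O-(diethoxyphosphorylacetyl) ester of 31 | CC(=O)[C@H](OC(=O)CP(=O)(OCC)OCC)[C@@H](O[Si](C)(C)C(C)(C)C)/C=C(\C)CC[C@@H]1[C@@]2(C)CCC[C@@](C)(CO[Si](CC)(CC)CC)[C@@H]2[C@@H](O[Si](CC)(CC)CC)C[C@@]1(C)O[Si](CC)(CC)CC
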